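**Retrosynthetic overview**

- The target comes from a C8/C3' diol of opposite carbinol configuration (double Appel inversion, last step), that from the C2-methylene compound (allylic C–H oxidation), that from a C6=C7 decalin.
- Feature used: ring B carries four contiguous stereocentres (C4a, C5, C8, C8a), but its C6–C7 edge is a bare CH2–CH2 unit. Ring B is therefore closed last at C6=C7 by ring-closing metathesis of a C5 vinyl arm and a C8 vinyl arm that stand trans on ring A.
- The arms: C5 by chelation-controlled vinyl Grignard addition to a C4a α-ketol; C4a by 1-ethoxyvinyllithium addition anti to the C8 arm; C8 by Shi epoxidation and selenoxide elimination of a propenyl group; C8a by Pd-catalysed decarboxylative asymmetric allylation.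
- Ring A is a Birch-reduced anisole that already carries the cyclopentane; C1' comes from Pd-catalysed asymmetric conjugate arylation of 3-methylcyclopentenone and C3' from CBS reduction.
- Ring order: cyclopentane (in the starting enone), then ring A (arene, dearomatised), then ring B (metathesis).

Key step: step 16

Remark: target locants (C1–C8a, C1'–C5') are used for every intermediate; each catalyst antipode is named from the usual sense of induction of its family and would be confirmed on the first product; 12 and 13 are C8a-epimer mixtures that converge at 15.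

**Route**

Step 1
Reactants: 1 3-methylcyclopent-2-en-1-one; 2 (3-methoxy-4-methylphenyl)boronic acid
Product: 3 (S)-3-(3-methoxy-4-methylphenyl)-3-methylcyclopentan-1-one
Conditions: Pd(OCOCF3)2 (5 mol%), (R)-4-tert-butyl-2-(pyridin-2-yl)-4,5-dihydrooxazole (6 mol%), NH4PF6, H2O, ClCH2CH2Cl, 40 °C
Reagents that add atoms: none
Why: Asymmetric conjugate addition of an arylboronic acid to a β-substituted cyclic enone under divalent palladium/pyridine-oxazoline catalysis; the ligand controls the face of aryl transfer and sets the quaternary C1'.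

Step 2
Reactants: 3 (S)-3-(3-methoxy-4-methylphenyl)-3-methylcyclopentan-1-one
Product: 5 (R)-4-(3-methoxy-4-methylphenyl)-4-methylcyclopent-2-en-1-one, via lithium enolate 4 (not isolated)
Conditions: LiN(i-Pr)2, THF, −78 °C; then PhS(Cl)=N-t-Bu, −78 °C
Reagents that add atoms: none
Why: Mukaiyama dehydrogenation (enolate sulfinimidoylation, then syn-elimination); only the enolate on the CH2 remote from the quaternary carbon has a β-hydrogen, so a single enone can form and C1' is untouched.

Step 3
Reactants: 5 (R)-4-(3-methoxy-4-methylphenyl)-4-methylcyclopent-2-en-1-one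
Product: 7 (R)-4-(3-methoxy-4-methylphenyl)-4,5,5-trimethylcyclopent-2-en-1-one, via monomethyl enone 6 (not isolated)
Conditions: NaH (3 equiv), MeI (excess), DME, 0 °C → rt
Reagents that add atoms: iodomethane, CI
Why: Exhaustive α'-alkylation of a 4,4-disubstituted cyclopentenone; C5 is the only enolisable position (C4 is quaternary), so both methyl groups go next to the quaternary carbon, a regiochemistry that direct alkylation of 3 would not give.

Step 4
Reactants: 7 (R)-4-(3-methoxy-4-methylphenyl)-4,5,5-trimethylcyclopent-2-en-1-one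
Product: 8 (R)-3-(3-methoxy-4-methylphenyl)-2,2,3-trimethylcyclopentan-1-one
Conditions: H2 (1 atm), 10% Pd on carbon, EtOAc, rt
Reagents that add atoms: none
Why: Heterogeneous hydrogenation of the disubstituted enone double bond; the arene and the hindered ketone should not be reduced.

Step 5
Reactants: 8 (R)-3-(3-methoxy-4-methylphenyl)-2,2,3-trimethylcyclopentan-1-one
Product: 9 (1S,3R)-3-(3-methoxy-4-methylphenyl)-2,2,3-trimethylcyclopentan-1-ol
Conditions: (R)-2-methyl-CBS-oxazaborolidine (0.5 equiv), BH3·SMe2, THF, 0 °C → rt; MeOH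
Reagents that add atoms: none
Why: Corey–Bakshi–Shibata reduction; the quaternary C2' side acts as the large group and the CH2 side as the small one, so the catalyst delivers hydride to give the (S)-carbinol at C3' (hydroxyl trans to the aryl group), the configuration needed for the later inversion.

Step 6
Reactants: 9 (1S,3R)-3-(3-methoxy-4-methylphenyl)-2,2,3-trimethylcyclopentan-1-ol
Product: 12 3-[(1R,3S)-3-hydroxy-1,2,2-trimethylcyclopentyl]-6-methylcyclohex-2-en-1-one (C6 epimers), via dihydroanisole 10 (not isolated), via unconjugated enone 11 (not isolated)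
Conditions: Li, NH3(l), t-BuOH, THF, −78 → −33 °C; NH4Cl; then 2 M HCl, THF, rt
Reagents that add atoms: water, O
Why: Birch reduction protonates the two unsubstituted positions ortho and meta to methoxy, leaving OMe, methyl and the tert-alkyl group on double bonds; acid then hydrolyses the enol ether and moves the double bond into conjugation, giving the ring A enone with the ketone at C4a.

Step 7
Reactants: 12 3-[(1R,3S)-3-hydroxy-1,2,2-trimethylcyclopentyl]-6-methylcyclohex-2-en-1-one
Product: 13 3-[(1R,3S)-3-(tert-butyldimethylsilyloxy)-1,2,2-trimethylcyclopentyl]-6-methylcyclohex-2-en-1-one (C6 epimers)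
Conditions: TBSOTf, 2,6-lutidine, CH2Cl2, −78 → 0 °C
Reagents that add atoms: tert-butyldimethylsilyl trifluoromethanesulfonate, CC(C)(C)[Si](C)(C)OS(=O)(=O)C(F)(F)F
Why: Silylation of a hindered secondary alcohol with the silyl triflate; with a pyridine base at low temperature the enone is not silylated.

Step 8
Reactants: 13 3-[(1R,3S)-3-(tert-butyldimethylsilyloxy)-1,2,2-trimethylcyclopentyl]-6-methylcyclohex-2-en-1-one; 14 allyl chloroformate
Product: 16 allyl 5-[(1R,3S)-3-(tert-butyldimethylsilyloxy)-1,2,2-trimethylcyclopentyl]-2-methylcyclohexa-1,5-dien-1-yl carbonate, via lithium dienolate 15 (not isolated)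
Conditions: LiN(i-Pr)2, THF, −78 °C; TMEDA; then 14, −78 → 0 °C
Reagents that add atoms: none
Why: Kinetic α'-deprotonation gives the cross-conjugated, tetrasubstituted enolate, which a chloroformate acylates on oxygen; the C8a epimers converge, and any C-acylated β-keto ester would also be a substrate for step 9.

Step 9
Reactants: 16 allyl 5-[(1R,3S)-3-(tert-butyldimethylsilyloxy)-1,2,2-trimethylcyclopentyl]-2-methylcyclohexa-1,5-dien-1-yl carbonate
Product: 17 (6R)-6-allyl-3-[(1R,3S)-3-(tert-butyldimethylsilyloxy)-1,2,2-trimethylcyclopentyl]-6-methylcyclohex-2-en-1-one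
Conditions: Pd2(dba)3 (2.5 mol%), (R)-4-tert-butyl-2-[2-(diphenylphosphino)phenyl]-4,5-dihydrooxazole (6.25 mol%), THF, 25 °C
Reagents that add atoms: none
Why: Decarboxylative asymmetric allylic alkylation (Tsuji allylation): zerovalent palladium ionises the allyl carbonate, CO2 is lost, and the enolate–allyl pair couples inside the chiral P,N pocket, so the quaternary C8a (R) is set by the ligand and not by the remote cyclopentane.

Step 10
Reactants: 17 (6R)-6-allyl-3-[(1R,3S)-3-(tert-butyldimethylsilyloxy)-1,2,2-trimethylcyclopentyl]-6-methylcyclohex-2-en-1-one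
Product: 18 (6R)-3-[(1R,3S)-3-(tert-butyldimethylsilyloxy)-1,2,2-trimethylcyclopentyl]-6-methyl-6-[(E)-prop-1-en-1-yl]cyclohex-2-en-1-one
Conditions: RuHCl(CO)(PPh3)3 (5 mol%), toluene, 80 °C
Reagents that add atoms: none
Why: Ruthenium hydride alkene isomerisation (hydrometalation, β-hydride elimination) moves the terminal double bond one position to the more stable (E)-propenyl group and stops there because C8a is quaternary.

Step 11
Reactants: 18 (6R)-3-[(1R,3S)-3-(tert-butyldimethylsilyloxy)-1,2,2-trimethylcyclopentyl]-6-methyl-6-[(E)-prop-1-en-1-yl]cyclohex-2-en-1-one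
Product: 19 (6R)-3-[(1R,3S)-3-(tert-butyldimethylsilyloxy)-1,2,2-trimethylcyclopentyl]-6-methyl-6-[(2S,3S)-3-methyloxiran-2-yl]cyclohex-2-en-1-one
Conditions: ent-Shi ketone (L-series 1,2:4,5-di-O-isopropylidene-erythro-2,3-hexodiulo-2,6-pyranose, 30 mol%), 2KHSO5·KHSO4·K2SO4, K2CO3, Bu4NHSO4, MeCN–CH2(OMe)2–aq. Na2B4O7 buffer, 0 °C
Reagents that add atoms: potassium peroxymonosulfate, [K+].[O-]S(=O)(=O)OO
Why: Shi asymmetric epoxidation of a trans-disubstituted alkene by a chiral dioxirane through a spiro transition state; the ketone antipode sets the C8–O configuration, and the electron-poor, hindered enone double bond does not react with the electrophilic oxidant.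

Step 12
Reactants: 19 (6R)-3-[(1R,3S)-3-(tert-butyldimethylsilyloxy)-1,2,2-trimethylcyclopentyl]-6-methyl-6-[(2S,3S)-3-methyloxiran-2-yl]cyclohex-2-en-1-one
Product: 22 (6R)-3-[(1R,3S)-3-(tert-butyldimethylsilyloxy)-1,2,2-trimethylcyclopentyl]-6-[(1R)-1-hydroxyprop-2-en-1-yl]-6-methylcyclohex-2-en-1-one, via hydroxy selenide 20 (not isolated), via selenoxide 21 (not isolated)
Conditions: (PhSe)2, NaBH4, EtOH, 0 °C → rt, then AcOH and 19, 60 °C; then 30% H2O2, THF, 0 °C → rt
Reagents that add atoms: none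
Why: Selenolate opens the epoxide at C7 (C8 is neopentylic) and selenoxide syn-elimination runs away from the carbinol onto the methyl group, so the terminal alkene forms with the C8–O bond untouched (8R); acetic acid buffering guards the quaternary β-hydroxy ketone against retro-aldol cleavage.

Step 13
Reactants: 22 (6R)-3-[(1R,3S)-3-(tert-butyldimethylsilyloxy)-1,2,2-trimethylcyclopentyl]-6-[(1R)-1-hydroxyprop-2-en-1-yl]-6-methylcyclohex-2-en-1-one
Product: 23 (6R)-6-[(1R)-1-(tert-butyldimethylsilyloxy)prop-2-en-1-yl]-3-[(1R,3S)-3-(tert-butyldimethylsilyloxy)-1,2,2-trimethylcyclopentyl]-6-methylcyclohex-2-en-1-one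
Conditions: TBSOTf, 2,6-lutidine, CH2Cl2, −78 °C
Reagents that add atoms: tert-butyldimethylsilyl trifluoromethanesulfonate, CC(C)(C)[Si](C)(C)OS(=O)(=O)C(F)(F)F
Why: Silyl triflate protection of the neopentylic allylic alcohol; the bulky, non-chelating silyl ether is what step 14 needs and it also shields C8–OH in step 18.

Step 14
Reactants: 23 (6R)-6-[(1R)-1-(tert-butyldimethylsilyloxy)prop-2-en-1-yl]-3-[(1R,3S)-3-(tert-butyldimethylsilyloxy)-1,2,2-trimethylcyclopentyl]-6-methylcyclohex-2-en-1-one; 24 ethyl vinyl ether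
Product: 27 1-[(1R,6R)-6-[(1R)-1-(tert-butyldimethylsilyloxy)prop-2-en-1-yl]-3-[(1R,3S)-3-(tert-butyldimethylsilyloxy)-1,2,2-trimethylcyclopentyl]-1-hydroxy-6-methylcyclohex-2-en-1-yl]ethan-1-one, via 1-ethoxyvinyllithium 25 (not isolated), via enol ether adduct 26 (not isolated)
Conditions: 24, t-BuLi, THF, −78 → 0 °C; then 23, −78 → −40 °C; then 0.5 M HCl, THF, 0 °C
Reagents that add atoms: water, O
Why: 1,2-Addition of an acyl anion equivalent to an enone that cannot enolise at C8a; the organolithium should enter anti to the bulky silyloxyallyl arm (pseudo-axial in the reactive conformer) and on the side of the C8a methyl, which puts the C4a hydroxyl cis to the C8 arm (4aR), and dilute acid then hydrolyses the enol ether to the methyl ketone.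

Step 15
Reactants: 27 the C4a α-hydroxy methyl ketone
Product: 28 (2R)-2-[(1R,6R)-6-[(1R)-1-(tert-butyldimethylsilyloxy)prop-2-en-1-yl]-3-[(1R,3S)-3-(tert-butyldimethylsilyloxy)-1,2,2-trimethylcyclopentyl]-1-hydroxy-6-methylcyclohex-2-en-1-yl]but-3-en-2-ol (1'R,3'S,4aR,5R,8R,8aR)
Conditions: CH2=CHMgBr (3 equiv), THF, −78 → −40 °C; aq. NH4Cl
Reagents that add atoms: vinylmagnesium bromide, C=C[Mg]Br
Why: Chelation-controlled (Cram chelate) Grignard addition: the magnesium alkoxide at C4a holds the C5 carbonyl syn, and the vinyl group enters from the side of the sp2 C4–H, away from the quaternary C8a, giving 5R.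

Step 16
Reactants: 28 ring A diene with the C4a/C5 diol arm and the C8 silyloxy arm
Product: 29 (4aR,5R,8R,8aR)-8-(tert-butyldimethylsilyloxy)-3-[(1R,3S)-3-(tert-butyldimethylsilyloxy)-1,2,2-trimethylcyclopentyl]-5,8a-dimethyl-1,5,8,8a-tetrahydronaphthalene-4a,5(2H)-diol
Conditions: RuCl2(H2IMes)(PCy3)(=CHPh) (second-generation Grubbs catalyst, 10 mol%), toluene (5 mM), 80 °C, argon sparge
Reagents that add atoms: none
Why: The ruthenium benzylidene exchanges onto one vinyl group, the new alkylidene adds across the other to a ruthenacyclobutane, and cycloreversion gives the C6=C7 bond with loss of ethylene over the cycle. The closest known reaction type is ruthenium-catalysed ring-closing metathesis of 1,7-dienes to cyclohexenes bearing free tertiary and protected secondary allylic oxygen groups. Ring B closes as a six-membered carbocycle by joining the terminal vinyl carbons C6 and C7 of arms that sit trans and pseudo-equatorial on C4a and C8a, the geometry that gives the trans ring fusion with the C4a hydroxyl and C8a methyl trans-diaxial. No stereocentre is formed; C4a, C5, C8 and C8a come from steps 9 to 15. The step needs chemoselectivity among three alkenes, and sterics secure it: the catalyst can load only on the two monosubstituted vinyl groups, while the trisubstituted C3=C4 bond lies between the quaternary C1' and C4a. High dilution and removal of ethylene counter oligomerisation and drive the closure.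

Step 17
Reactants: 29 C6=C7 decalin diol
Product: 30 (4aR,5R,8R,8aR)-8-(tert-butyldimethylsilyloxy)-3-[(1R,3S)-3-(tert-butyldimethylsilyloxy)-1,2,2-trimethylcyclopentyl]-5,8a-dimethyl-1,2,4a,5,6,7,8,8a-octahydronaphthalene-4a,5-diol
Conditions: H2 (4 atm), RhCl(PPh3)3 (10 mol%), benzene–EtOH, rt
Reagents that add atoms: none
Why: Homogeneous hydrogenation with Wilkinson's catalyst reduces the disubstituted C6=C7 bond and should leave the trisubstituted, doubly neopentylic C3=C4 bond and the allylic C–O bonds intact.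

Step 18
Reactants: 30 saturated ring B diol
Product: 31 (4aR,5R,8R,8aR)-8-(tert-butyldimethylsilyloxy)-3-[(1S,3S)-3-(tert-butyldimethylsilyloxy)-1,2,2-trimethylcyclopentyl]-4a,5-dihydroxy-5,8a-dimethyl-4a,5,6,7,8,8a-hexahydronaphthalen-2(1H)-one
Conditions: Rh2(cap)4 (cap = caprolactamate, 1 mol%), t-BuOOH (5 equiv), K2CO3, CH2Cl2, rt
Reagents that add atoms: tert-butyl hydroperoxide, CC(C)(C)OO
Why: Allylic C–H oxidation by tert-butylperoxy radicals: C2 is the only allylic carbon with hydrogen (C4a and C1' are quaternary), the allyl radical should be trapped at C2 and not at the neopentylic C4, and the peroxide collapses to the enone; both secondary hydroxyls are silylated and the tertiary ones cannot be oxidised.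

Step 19
Reactants: 31 bis-silylated γ-hydroxy enone
Product: 32 (4aR,5R,8R,8aR)-4a,5,8-trihydroxy-3-[(1S,3S)-3-hydroxy-1,2,2-trimethylcyclopentyl]-5,8a-dimethyl-4a,5,6,7,8,8a-hexahydronaphthalen-2(1H)-one
Conditions: HF·pyridine, pyridine, THF, 0 °C → 40 °C
Reagents that add atoms: none
Why: Fluoride-driven cleavage of both silyl ethers under buffered, weakly acidic conditions, which avoids base-induced vinylogous retro-aldol opening at C4a–C5.

Step 20
Reactants: 32 tetraol enone
Product: 33 (4aR,5R,8S,8aS)-8-bromo-3-[(1R,3R)-3-bromo-1,2,2-trimethylcyclopentyl]-4a,5-dihydroxy-5,8a-dimethyl-4a,5,6,7,8,8a-hexahydronaphthalen-2(1H)-one (CNP0216929.1)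
Conditions: CBr4, P(n-C8H17)3, toluene, 70 °C
Reagents that add atoms: carbon tetrabromide, BrC(Br)(Br)Br
Why: Appel reaction with the more nucleophilic trialkylphosphine: the two secondary hydroxyls form alkoxyphosphonium ions and bromide displaces them by SN2 with inversion at C8 (axial OH to equatorial Br) and at C3'; the tertiary hydroxyls should not react, and the enone deactivates C4a–OH toward ionisation.

**Compound list**

1 | 3-methylcyclopent-2-en-1-one | CC1=CC(=O)CC1 | starting material
2 | (3-methoxy-4-methylphenyl)boronic acid | COc1cc(ccc1C)B(O)O | starting material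
3 | (S)-3-(3-methoxy-4-methylphenyl)-3-methylcyclopentan-1-one | O=C1CC[C@@](C)(C1)c1ccc(C)c(OC)c1 | intermediate
4 | lithium enolate of 3 on the CH2 remote from the quaternary carbon | [Li]OC1=CC[C@@](C)(C1)c1ccc(C)c(OC)c1 | intermediate (not isolated)
5 | (R)-4-(3-methoxy-4-methylphenyl)-4-methylcyclopent-2-en-1-one | O=C1C=C[C@@](C)(C1)c1ccc(C)c(OC)c1 | intermediate
6 | (4S)-4-(3-methoxy-4-methylphenyl)-4,5-dimethylcyclopent-2-en-1-one (C5 epimers) | CC1C(=O)C=C[C@]1(C)c1ccc(C)c(OC)c1 | intermediate (not isolated)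
7 | (R)-4-(3-methoxy-4-methylphenyl)-4,5,5-trimethylcyclopent-2-en-1-one | CC1(C)C(=O)C=C[C@]1(C)c1ccc(C)c(OC)c1 | intermediate
8 | (R)-3-(3-methoxy-4-methylphenyl)-2,2,3-trimethylcyclopentan-1-one | CC1(C)C(=O)CC[C@]1(C)c1ccc(C)c(OC)c1 | intermediate
9 | (1S,3R)-3-(3-methoxy-4-methylphenyl)-2,2,3-trimethylcyclopentan-1-ol | CC1(C)[C@@H](O)CC[C@]1(C)c1ccc(C)c(OC)c1 | intermediate
10 | (1S,3R)-3-(5-methoxy-4-methylcyclohexa-1,4-dien-1-yl)-2,2,3-trimethylcyclopentan-1-ol | CC1(C)[C@@H](O)CC[C@]1(C)C1=CCC(C)=C(OC)C1 | intermediate (not isolated)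
11 | 3-[(1R,3S)-3-hydroxy-1,2,2-trimethylcyclopentyl]-6-methylcyclohex-3-en-1-one (C6 epimers) | CC1(C)[C@@H](O)CC[C@]1(C)C1=CCC(C)C(=O)C1 | intermediate (not isolated)
12 | 3-[(1R,3S)-3-hydroxy-1,2,2-trimethylcyclopentyl]-6-methylcyclohex-2-en-1-one (C6 epimers) | CC1(C)[C@@H](O)CC[C@]1(C)C1=CC(=O)C(C)CC1 | intermediate
13 | 3-[(1R,3S)-3-(tert-butyldimethylsilyloxy)-1,2,2-trimethylcyclopentyl]-6-methylcyclohex-2-en-1-one (C6 epimers) | CC1(C)[C@@H](O[Si](C)(C)C(C)(C)C)CC[C@]1(C)C1=CC(=O)C(C)CC1 | intermediate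
14 | allyl chloroformate | C=CCOC(=O)Cl | starting material
15 | lithium dienolate of 13 (O–C4a=C8a) | CC1(C)[C@@H](O[Si](C)(C)C(C)(C)C)CC[C@]1(C)C1=CC(O[Li])=C(C)CC1 | intermediate (not isolated)
16 | allyl 5-[(1R,3S)-3-(tert-butyldimethylsilyloxy)-1,2,2-trimethylcyclopentyl]-2-methylcyclohexa-1,5-dien-1-yl carbonate | CC1(C)[C@@H](O[Si](C)(C)C(C)(C)C)CC[C@]1(C)C1=CC(OC(=O)OCC=C)=C(C)CC1 | intermediate
17 | (6R)-6-allyl-3-[(1R,3S)-3-(tert-butyldimethylsilyloxy)-1,2,2-trimethylcyclopentyl]-6-methylcyclohex-2-en-1-one | CC1(C)[C@@H](O[Si](C)(C)C(C)(C)C)CC[C@]1(C)C1=CC(=O)[C@@](C)(CC=C)CC1 | intermediate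
18 | (6R)-3-[(1R,3S)-3-(tert-butyldimethylsilyloxy)-1,2,2-trimethylcyclopentyl]-6-methyl-6-[(E)-prop-1-en-1-yl]cyclohex-2-en-1-one | CC1(C)[C@@H](O[Si](C)(C)C(C)(C)C)CC[C@]1(C)C1=CC(=O)[C@@](C)(/C=C/C)CC1 | intermediate
19 | (6R)-3-[(1R,3S)-3-(tert-butyldimethylsilyloxy)-1,2,2-trimethylcyclopentyl]-6-methyl-6-[(2S,3S)-3-methyloxiran-2-yl]cyclohex-2-en-1-one | CC1(C)[C@@H](O[Si](C)(C)C(C)(C)C)CC[C@]1(C)C1=CC(=O)[C@@](C)([C@@H]2O[C@H]2C)CC1 | intermediate
20 | (6R)-3-[(1R,3S)-3-(tert-butyldimethylsilyloxy)-1,2,2-trimethylcyclopentyl]-6-[(1S,2R)-1-hydroxy-2-(phenylselanyl)propyl]-6-methylcyclohex-2-en-1-one | CC1(C)[C@@H](O[Si](C)(C)C(C)(C)C)CC[C@]1(C)C1=CC(=O)[C@@](C)([C@H](O)[C@@H](C)[Se]c2ccccc2)CC1 | intermediate (not isolated)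
21 | selenoxide of 20 (Se configuration open) | CC1(C)[C@@H](O[Si](C)(C)C(C)(C)C)CC[C@]1(C)C1=CC(=O)[C@@](C)([C@H](O)[C@@H](C)[Se](=O)c2ccccc2)CC1 | intermediate (not isolated)
22 | (6R)-3-[(1R,3S)-3-(tert-butyldimethylsilyloxy)-1,2,2-trimethylcyclopentyl]-6-[(1R)-1-hydroxyprop-2-en-1-yl]-6-methylcyclohex-2-en-1-one | CC1(C)[C@@H](O[Si](C)(C)C(C)(C)C)CC[C@]1(C)C1=CC(=O)[C@@](C)([C@H](O)C=C)CC1 | intermediate
23 | (6R)-6-[(1R)-1-(tert-butyldimethylsilyloxy)prop-2-en-1-yl]-3-[(1R,3S)-3-(tert-butyldimethylsilyloxy)-1,2,2-trimethylcyclopentyl]-6-methylcyclohex-2-en-1-one | CC1(C)[C@@H](O[Si](C)(C)C(C)(C)C)CC[C@]1(C)C1=CC(=O)[C@@](C)([C@H](O[Si](C)(C)C(C)(C)C)C=C)CC1 | intermediate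
24 | ethyl vinyl ether | CCOC=C | starting material
25 | 1-ethoxyvinyllithium | [Li]C(=C)OCC | intermediate (not isolated)
26 | (1R,6R)-6-[(1R)-1-(tert-butyldimethylsilyloxy)prop-2-en-1-yl]-3-[(1R,3S)-3-(tert-butyldimethylsilyloxy)-1,2,2-trimethylcyclopentyl]-1-(1-ethoxyvinyl)-6-methylcyclohex-2-en-1-ol (lithium alkoxide in the flask) | CC1(C)[C@@H](O[Si](C)(C)C(C)(C)C)CC[C@]1(C)C1=C[C@](O)(C(=C)OCC)[C@@](C)([C@H](O[Si](C)(C)C(C)(C)C)C=C)CC1 | intermediate (not isolated)
27 | 1-[(1R,6R)-6-[(1R)-1-(tert-butyldimethylsilyloxy)prop-2-en-1-yl]-3-[(1R,3S)-3-(tert-butyldimethylsilyloxy)-1,2,2-trimethylcyclopentyl]-1-hydroxy-6-methylcyclohex-2-en-1-yl]ethan-1-one | CC1(C)[C@@H](O[Si](C)(C)C(C)(C)C)CC[C@]1(C)C1=C[C@](O)(C(C)=O)[C@@](C)([C@H](O[Si](C)(C)C(C)(C)C)C=C)CC1 | intermediate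
28 | (2R)-2-[(1R,6R)-6-[(1R)-1-(tert-butyldimethylsilyloxy)prop-2-en-1-yl]-3-[(1R,3S)-3-(tert-butyldimethylsilyloxy)-1,2,2-trimethylcyclopentyl]-1-hydroxy-6-methylcyclohex-2-en-1-yl]but-3-en-2-ol | CC1(C)[C@@H](O[Si](C)(C)C(C)(C)C)CC[C@]1(C)C1=C[C@](O)([C@](C)(O)C=C)[C@@](C)([C@H](O[Si](C)(C)C(C)(C)C)C=C)CC1 | intermediate
29 | (4aR,5R,8R,8aR)-8-(tert-butyldimethylsilyloxy)-3-[(1R,3S)-3-(tert-butyldimethylsilyloxy)-1,2,2-trimethylcyclopentyl]-5,8a-dimethyl-1,5,8,8a-tetrahydronaphthalene-4a,5(2H)-diol | CC1(C)[C@@H](O[Si](C)(C)C(C)(C)C)CC[C@]1(C)C1=C[C@]2(O)[C@](C)(O)C=C[C@@H](O[Si](C)(C)C(C)(C)C)[C@@]2(C)CC1 | intermediate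
30 | (4aR,5R,8R,8aR)-8-(tert-butyldimethylsilyloxy)-3-[(1R,3S)-3-(tert-butyldimethylsilyloxy)-1,2,2-trimethylcyclopentyl]-5,8a-dimethyl-1,2,4a,5,6,7,8,8a-octahydronaphthalene-4a,5-diol | CC1(C)[C@@H](O[Si](C)(C)C(C)(C)C)CC[C@]1(C)C1=C[C@]2(O)[C@](C)(O)CC[C@@H](O[Si](C)(C)C(C)(C)C)[C@@]2(C)CC1 | intermediate
31 | (4aR,5R,8R,8aR)-8-(tert-butyldimethylsilyloxy)-3-[(1S,3S)-3-(tert-butyldimethylsilyloxy)-1,2,2-trimethylcyclopentyl]-4a,5-dihydroxy-5,8a-dimethyl-4a,5,6,7,8,8a-hexahydronaphthalen-2(1H)-one | CC1(C)[C@@H](O[Si](C)(C)C(C)(C)C)CC[C@]1(C)C1=C[C@]2(O)[C@](C)(O)CC[C@@H](O[Si](C)(C)C(C)(C)C)[C@@]2(C)CC1=O | intermediate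
32 | (4aR,5R,8R,8aR)-4a,5,8-trihydroxy-3-[(1S,3S)-3-hydroxy-1,2,2-trimethylcyclopentyl]-5,8a-dimethyl-4a,5,6,7,8,8a-hexahydronaphthalen-2(1H)-one | CC1(C)[C@@H](O)CC[C@]1(C)C1=C[C@]2(O)[C@](C)(O)CC[C@@H](O)[C@@]2(C)CC1=O | intermediate
33 | (4aR,5R,8S,8aS)-8-bromo-3-[(1R,3R)-3-bromo-1,2,2-trimethylcyclopentyl]-4a,5-dihydroxy-5,8a-dimethyl-4a,5,6,7,8,8a-hexahydronaphthalen-2(1H)-one | CC1(C)[C@H](Br)CC[C@]1(C)C1=C[C@]2(O)[C@](C)(O)CC[C@H](Br)[C@@]2(C)CC1=O | target

**Totals and risks**

Total step count: 20. Longest linear sequence: 20 steps (1 to 33).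

Steps most likely to fail:

1. Step 20 (double bromination). Both carbinols are neopentylic. At C8 the axial leaving group is anti-periplanar to the C8a methyl, so methyl migration or elimination may outrun direct displacement; the syn-axial C4a hydroxyl may also tie up the phosphonium centre as a cyclic phosphorane. Fallback, setting out from 32: sulfonylation of the two secondary hydroxyls with ClCH2SO2Cl and pyridine should give the bis(chloromethanesulfonate) F1, which is then displaced with LiBr in toluene–DMF at 60–80 °C, returning to the route at 33. This separates activation from substitution and uses a discrete leaving group in a weakly ionising medium.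

2. Step 14 (addition at C4a). Facial selectivity may be poor or reversed if the conformer with an axial C8a methyl controls the approach, which would place the new carbon cis to the C8 arm. Fallback, setting out from 23: Wittig ethylidenation (EtPPh3Br, KOt-Bu, toluene, 80 °C) should give the exocyclic ethylidene diene F2. OsO4/NMO dihydroxylation of the exocyclic double bond then makes oxygen the incoming group, so the same facial preference that misdirects carbon would place the C4a oxygen cis to the C8 arm, giving the diol F3. Oxidation of its secondary carbinol with SO3·pyridine/DMSO/Et3N returns to the route at 27.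

3. Step 16 (ring-closing metathesis). Both vinyl groups are attached to carbons next to quaternary centres, so catalyst loading may be slow and thermal catalyst decay or alkene isomerisation may compete. Fallback (relay metathesis), setting out from 27: chelation-controlled addition of (E)-3-(allyloxy)prop-1-en-1-ylmagnesium bromide in place of the vinyl reagent should give the relay triene F4. The second-generation Grubbs catalyst then loads on the unhindered allyl ether, expels 2,5-dihydrofuran to place the alkylidene at C6, and closes onto the C8 vinyl group, returning to the route at 29.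

Further compounds
F1 | step 20 | bis(chloromethanesulfonate) of 32 at C8 and C3' | CC1(C)[C@@H](OS(=O)(=O)CCl)CC[C@]1(C)C1=C[C@]2(O)[C@](C)(O)CC[C@@H](OS(=O)(=O)CCl)[C@@]2(C)CC1=O
F2 | step 14 | exocyclic ethylidene diene from 23 (C4a=CH–CH3, geometry open) | CC1(C)[C@@H](O[Si](C)(C)C(C)(C)C)CC[C@]1(C)C1=CC(=CC)[C@@](C)([C@H](O[Si](C)(C)C(C)(C)C)C=C)CC1
F3 | step 14 | C4a,C5-diol from F2 (4aR, C5 open) | CC1(C)[C@@H](O[Si](C)(C)C(C)(C)C)CC[C@]1(C)C1=C[C@](O)(C(C)O)[C@@](C)([C@H](O[Si](C)(C)C(C)(C)C)C=C)CC1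
F4 | step 16 | relay triene: 28 with the C5 vinyl group replaced by (E)-3-(allyloxy)prop-1-en-1-yl | CC1(C)[C@@H](O[Si](C)(C)C(C)(C)C)CC[C@]1(C)C1=C[C@](O)([C@](C)(O)/C=C/COCC=C)[C@@](C)([C@H](O[Si](C)(C)C(C)(C)C)C=C)CC1
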